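**Plan**

- Retrosynthesis first cuts the two trisubstituted C2''=C3'' alkenes of the 3-methylbut-2-enyl chains (back to allyl groups). It then cuts the two aryl–CH2 bonds at C3' and C5' (back to 4'-O-allyl ethers), and last the Cα–Cβ bond of the three-carbon bridge (back to an acetophenone and a benzaldehyde).
- Enabling feature: C3' and C5' of ring A both lie ortho to the 4'-oxygen. Each chain can therefore arrive as an allyl group by a (3,3) shift from O4' and receive its isopropylidene terminus afterwards, which excludes reverse-prenyl and O-prenyl isomers.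
- Forward: ring B aldehyde and ring A ketone are joined by Claisen–Schmidt condensation, and the enone is hydrogenated while no other alkene is present. Two O-allylation/Claisen rounds then fill C3' and C5', the ring B acetal is removed, and a twofold cross-metathesis completes the target.
- No ring is formed at any stage; rings A and B come from the starting materials.
- Stereochemistry: the target has no stereocentre and its alkenes carry two identical methyl groups, so nothing needs control; the E chalcone alkene is transient.

Key step: step 10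

Remark: the first Claisen rearrangement is drawn as delivering the allyl group to C3'. Any C5' isomer formed alongside can be carried forward, because the second round fills the other position and both converge on compound 15.

**Step 1**
Reactants: 1 4-hydroxybenzaldehyde
Product: 2 4-(methoxymethoxy)benzaldehyde
Conditions: MOMCl, K2CO3, acetone, 0 °C to rt
Reagents that add atoms: chloromethyl methyl ether (MOMCl), COCCl
Why: Williamson-type O-alkylation of the phenoxide by the highly electrophilic chloromethyl ether gives a MOM acetal that withstands the later KOH, K2CO3, hydrogenation and thermal steps.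

**Step 2**
Reactants: 3 2,4-dihydroxyacetophenone
Product: 4 1-[4-(benzyloxy)-2-hydroxyphenyl]ethanone
Conditions: BnBr, K2CO3, acetone, reflux
Reagents that add atoms: benzyl bromide, BrCc1ccccc1
Why: Williamson ether synthesis is selective for the 4-hydroxyl because the 2-hydroxyl is hydrogen-bonded to the ketone and far less nucleophilic under K2CO3 in acetone.

**Step 3**
Reactants: 4 1-[4-(benzyloxy)-2-hydroxyphenyl]ethanone; 2 4-(methoxymethoxy)benzaldehyde
Product: 6 (E)-1-[4-(benzyloxy)-2-hydroxyphenyl]-3-[4-(methoxymethoxy)phenyl]prop-2-en-1-one, via aldol adduct 5 (not isolated)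
Conditions: KOH, EtOH/H2O, rt; then 1 M HCl, 0 °C
Reagents that add atoms: none
Why: Claisen–Schmidt condensation, in which the ketone enolate adds to the non-enolisable aldehyde and the aldol adduct loses water by an E1cB pathway to the conjugated E enone, the MOM and benzyl ethers being inert to hydroxide.

**Step 4**
Reactants: 6 (E)-1-[4-(benzyloxy)-2-hydroxyphenyl]-3-[4-(methoxymethoxy)phenyl]prop-2-en-1-one
Product: 8 1-(2,4-dihydroxyphenyl)-3-[4-(methoxymethoxy)phenyl]propan-1-one, via benzyl ether dihydrochalcone 7 (not isolated)
Conditions: H2 (1 atm), 10% Pd/C, EtOAc/MeOH, rt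
Reagents that add atoms: none
Why: Heterogeneous catalytic hydrogenation saturates the enone alkene and hydrogenolyses the benzyl ether in one flask while the molecule holds no other alkene, and the hydrogen-bonded aryl ketone and the MOM acetal are expected to persist at atmospheric pressure.

**Step 5**
Reactants: 8 1-(2,4-dihydroxyphenyl)-3-[4-(methoxymethoxy)phenyl]propan-1-one; 9 allyl bromide
Product: 10 1-[4-(allyloxy)-2-hydroxyphenyl]-3-[4-(methoxymethoxy)phenyl]propan-1-one
Conditions: K2CO3, acetone, reflux
Reagents that add atoms: none
Why: Williamson ether synthesis on the more acidic, non-chelated 4'-hydroxyl places the allyl group on the oxygen flanked by C3' and C5'.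

**Step 6**
Reactants: 10 1-[4-(allyloxy)-2-hydroxyphenyl]-3-[4-(methoxymethoxy)phenyl]propan-1-one
Product: 12 1-(3-allyl-2,4-dihydroxyphenyl)-3-[4-(methoxymethoxy)phenyl]propan-1-one, via ortho-dienone 11 (not isolated)
Conditions: N,N-diethylaniline, 200 °C, argon
Reagents that add atoms: none
Why: Aromatic Claisen rearrangement, a concerted (3,3) sigmatropic shift from O4' to the ortho carbon followed by tautomerisation of the dienone, with C3' favoured by the bond fixation that the chelated 2'-hydroxy ketone imposes on ring A.

**Step 7**
Reactants: 12 1-(3-allyl-2,4-dihydroxyphenyl)-3-[4-(methoxymethoxy)phenyl]propan-1-one; 9 allyl bromide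
Product: 13 1-[3-allyl-4-(allyloxy)-2-hydroxyphenyl]-3-[4-(methoxymethoxy)phenyl]propan-1-one
Conditions: K2CO3, acetone, reflux
Reagents that add atoms: none
Why: Williamson ether synthesis again distinguishes the free 4'-hydroxyl from the chelated 2'-hydroxyl, as in step 5.

**Step 8**
Reactants: 13 1-[3-allyl-4-(allyloxy)-2-hydroxyphenyl]-3-[4-(methoxymethoxy)phenyl]propan-1-one
Product: 15 1-(3,5-diallyl-2,4-dihydroxyphenyl)-3-[4-(methoxymethoxy)phenyl]propan-1-one, via ortho-dienone 14 (not isolated)
Conditions: N,N-diethylaniline, 200 °C, argon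
Reagents that add atoms: none
Why: Second aromatic Claisen rearrangement, in which the (3,3) shift can end productively only at C5' because C3' is occupied, and tautomerisation then gives the 3',5'-diallyl resorcinol.

**Step 9**
Reactants: 15 1-(3,5-diallyl-2,4-dihydroxyphenyl)-3-[4-(methoxymethoxy)phenyl]propan-1-one
Product: 16 1-(3,5-diallyl-2,4-dihydroxyphenyl)-3-(4-hydroxyphenyl)propan-1-one
Conditions: conc. HCl (cat.), MeOH, 50 °C
Reagents that add atoms: none
Why: Acid-catalysed acetal exchange with methanol (MOM ether cleavage) frees the ring B phenol while the side chains are still acid-tolerant allyl groups, so the prenyl alkenes made later never meet acid and cannot cyclise onto the neighbouring phenols to chromans.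

**Step 10**
Reactants: 16 1-(3,5-diallyl-2,4-dihydroxyphenyl)-3-(4-hydroxyphenyl)propan-1-one; 17 2-methyl-2-butene
Product: 20 gancaonin J, via 3'-allyl-5'-prenyl triol 18 (not isolated), via 5'-allyl-3'-prenyl triol 19 (not isolated)
Conditions: second-generation Grubbs catalyst RuCl2(H2IMes)(PCy3)(=CHPh) (5 mol%), 1,4-benzoquinone (10 mol%), 2-methyl-2-butene (large excess)/CH2Cl2, 40 °C, sealed tube
Reagents that add atoms: none
Why: Twofold olefin cross-metathesis: after loss of PCy3 the ruthenium alkylidene adds each terminal allyl alkene in a (2+2) cycloaddition, the ruthenacyclobutane opens by cycloreversion, and turnover with 2-methyl-2-butene transfers the isopropylidene unit and releases volatile propene. The closest known reaction type is the conversion of ortho-allylphenols into ortho-prenylphenols with 2-methyl-2-butene under the same catalyst, which tolerates free phenols and aryl ketones. No ring is closed, since the two allyl groups sit meta to each other across the 4'-hydroxyl and ring closure would need a strained bridged ring. No stereocentre is formed, and the new alkenes bear two identical methyl groups, so no E/Z isomers exist. The step needs complete exchange at both the C3' and the C5' chain without migration of the allyl double bonds into conjugation with ring A. This is secured by the fast-reacting monosubstituted termini, the large excess of partner used as co-solvent, trisubstituted products that do not re-enter the cycle, and benzoquinone, which intercepts ruthenium hydride species.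

**Compound list**

1 | 4-hydroxybenzaldehyde | O=Cc1ccc(O)cc1 | starting material
2 | 4-(methoxymethoxy)benzaldehyde | COCOc1ccc(C=O)cc1 | intermediate
3 | 2,4-dihydroxyacetophenone | CC(=O)c1ccc(O)cc1O | starting material
4 | 1-[4-(benzyloxy)-2-hydroxyphenyl]ethanone | CC(=O)c1ccc(OCc2ccccc2)cc1O | intermediate
5 | 1-[4-(benzyloxy)-2-hydroxyphenyl]-3-hydroxy-3-[4-(methoxymethoxy)phenyl]propan-1-one (racemic aldol adduct, not isolated) | COCOc1ccc(C(O)CC(=O)c2ccc(OCc3ccccc3)cc2O)cc1 | intermediate
6 | (E)-1-[4-(benzyloxy)-2-hydroxyphenyl]-3-[4-(methoxymethoxy)phenyl]prop-2-en-1-one | COCOc1ccc(/C=C/C(=O)c2ccc(OCc3ccccc3)cc2O)cc1 | intermediate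
7 | 1-[4-(benzyloxy)-2-hydroxyphenyl]-3-[4-(methoxymethoxy)phenyl]propan-1-one (not isolated) | COCOc1ccc(CCC(=O)c2ccc(OCc3ccccc3)cc2O)cc1 | intermediate
8 | 1-(2,4-dihydroxyphenyl)-3-[4-(methoxymethoxy)phenyl]propan-1-one | COCOc1ccc(CCC(=O)c2ccc(O)cc2O)cc1 | intermediate
9 | allyl bromide (3-bromoprop-1-ene) | C=CCBr | starting material
10 | 1-[4-(allyloxy)-2-hydroxyphenyl]-3-[4-(methoxymethoxy)phenyl]propan-1-one | C=CCOc1ccc(C(=O)CCc2ccc(OCOC)cc2)c(O)c1 | intermediate
11 | 6-allyl-5-hydroxy-4-{3-[4-(methoxymethoxy)phenyl]propanoyl}cyclohexa-2,4-dien-1-one (racemic keto tautomer of 12, not isolated) | C=CCC1C(=O)C=CC(C(=O)CCc2ccc(OCOC)cc2)=C1O | intermediate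
12 | 1-(3-allyl-2,4-dihydroxyphenyl)-3-[4-(methoxymethoxy)phenyl]propan-1-one | C=CCc1c(O)ccc(C(=O)CCc2ccc(OCOC)cc2)c1O | intermediate
13 | 1-[3-allyl-4-(allyloxy)-2-hydroxyphenyl]-3-[4-(methoxymethoxy)phenyl]propan-1-one | C=CCOc1ccc(C(=O)CCc2ccc(OCOC)cc2)c(O)c1CC=C | intermediate
14 | 2,6-diallyl-3-hydroxy-4-{3-[4-(methoxymethoxy)phenyl]propanoyl}cyclohexa-2,4-dien-1-one (racemic keto tautomer of 15, not isolated) | C=CCC1C=C(C(=O)CCc2ccc(OCOC)cc2)C(O)=C(CC=C)C1=O | intermediate
15 | 1-(3,5-diallyl-2,4-dihydroxyphenyl)-3-[4-(methoxymethoxy)phenyl]propan-1-one | C=CCc1cc(C(=O)CCc2ccc(OCOC)cc2)c(O)c(CC=C)c1O | intermediate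
16 | 1-(3,5-diallyl-2,4-dihydroxyphenyl)-3-(4-hydroxyphenyl)propan-1-one | C=CCc1cc(C(=O)CCc2ccc(O)cc2)c(O)c(CC=C)c1O | intermediate
17 | 2-methyl-2-butene | CC=C(C)C | starting material
18 | 1-[3-allyl-2,4-dihydroxy-5-(3-methylbut-2-enyl)phenyl]-3-(4-hydroxyphenyl)propan-1-one (not isolated) | CC(C)=CCc1cc(C(=O)CCc2ccc(O)cc2)c(O)c(CC=C)c1O | intermediate
19 | 1-[5-allyl-2,4-dihydroxy-3-(3-methylbut-2-enyl)phenyl]-3-(4-hydroxyphenyl)propan-1-one (not isolated) | C=CCc1cc(C(=O)CCc2ccc(O)cc2)c(O)c(CC=C(C)C)c1O | intermediate
20 | gancaonin J, 1-[2,4-dihydroxy-3,5-bis(3-methylbut-2-enyl)phenyl]-3-(4-hydroxyphenyl)propan-1-one | CC(C)=CCc1cc(C(=O)CCc2ccc(O)cc2)c(O)c(CC=C(C)C)c1O | target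

**Step count**

Total: 10 steps. Longest linear sequence: 9 steps (steps 2 to 10 from compound 3; the branch from compound 1 through steps 1 and 3 to 10 is equally long).

**Steps most likely to fail**

Step 10. Ruthenium hydride species formed from the catalyst in the presence of three free phenols may shift the allyl double bonds into conjugation with ring A. Turnover may also stall after the first exchange if the chelating 2'-hydroxy ketone or a phenoxide ties up ruthenium. The fallback removes the phenolic protons from the substrate and sets out from compound 16. Exhaustive acetylation (Ac2O, pyridine, DMAP, CH2Cl2) should give 4-[3-(2,4-diacetoxy-3,5-diallylphenyl)-3-oxopropyl]phenyl acetate F1. Cross-metathesis of this non-chelating, non-acidic substrate with 2-methyl-2-butene under the second-generation Grubbs catalyst RuCl2(H2IMes)(PCy3)(=CHPh) should give gancaonin J triacetate F2. Mild methanolysis (K2CO3, MeOH, rt), which leaves prenyl groups untouched, returns to the route at compound 20.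

Step 6 (the same concern holds for step 8). At 200 °C the MOM acetal may be lost, the new ortho-allylphenol may cyclise to a 2-methyl-2,3-dihydrobenzofuran, or the allyl ether may simply cleave. The fallback forms both aryl–allyl bonds by cross-coupling instead of sigmatropic shifts and sets out from compound 8. Phenol-directed iodination with N-iodosuccinimide in DMF at 0 °C should hit the two activated positions of ring A and leave the MOM-bearing ring B alone. This gives 1-(2,4-dihydroxy-3,5-diiodophenyl)-3-[4-(methoxymethoxy)phenyl]propan-1-one F3. A twofold Stille coupling with allyltributylstannane (Pd(PPh3)4, DMF, 90 °C) returns to the route at compound 15 and bypasses steps 5 to 8.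

Step 4. The aryl ketone may be over-reduced to the benzylic alcohol or methylene before hydrogenolysis of the benzyl ether is complete. The fallback avoids hydrogen gas and the benzyl group and sets out from compound 3. Selective allylation with allyl bromide 9 (K2CO3, acetone, reflux) gives 1-[4-(allyloxy)-2-hydroxyphenyl]ethanone F4. Claisen–Schmidt condensation with compound 2 (KOH, EtOH/H2O) gives (E)-1-[4-(allyloxy)-2-hydroxyphenyl]-3-[4-(methoxymethoxy)phenyl]prop-2-en-1-one F5. Copper hydride conjugate reduction (Stryker's reagent [(Ph3P)CuH]6 with excess polymethylhydrosiloxane in toluene, fluoride work-up to free the transiently silylated phenol) reduces enones but not isolated allyl alkenes. It returns to the route at compound 10 and bypasses steps 2, 4 and 5.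

**Further compounds**

F1 | step 10 | 4-[3-(2,4-diacetoxy-3,5-diallylphenyl)-3-oxopropyl]phenyl acetate | C=CCc1cc(C(=O)CCc2ccc(OC(C)=O)cc2)c(OC(C)=O)c(CC=C)c1OC(C)=O
F2 | step 10 | gancaonin J triacetate | CC(C)=CCc1cc(C(=O)CCc2ccc(OC(C)=O)cc2)c(OC(C)=O)c(CC=C(C)C)c1OC(C)=O
F3 | step 6 | 1-(2,4-dihydroxy-3,5-diiodophenyl)-3-[4-(methoxymethoxy)phenyl]propan-1-one | COCOc1ccc(CCC(=O)c2cc(I)c(O)c(I)c2O)cc1
F4 | step 4 | 1-[4-(allyloxy)-2-hydroxyphenyl]ethanone | CC(=O)c1ccc(OCC=C)cc1O
F5 | step 4 | (E)-1-[4-(allyloxy)-2-hydroxyphenyl]-3-[4-(methoxymethoxy)phenyl]prop-2-en-1-one | C=CCOc1ccc(C(=O)/C=C/c2ccc(OCOC)cc2)c(O)c1
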